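The γ-butyrolactone is disconnected at C4–C5, the bond between the ring O–CH2 carbon and the carbon bearing the 3,4-dimethoxybenzyl arm. The key step exploits that C5 is a lone methylene between ring oxygen O1 and C4, and that C4 carries a CH2–aryl group. A chloromethyl ester of an (R)-2-(arylmethyl)but-3-enoic acid is activated by nickel to an acyloxymethyl radical, which closes the five-membered lactone ring 5-exo onto the vinyl group. The exocyclic radical is arylated with 4-iodoveratrole in the same operation. One step thus builds the ring, the C4 stereocentre (trans, directed by C3) and the second aryl arm. The C3 centre comes from an Evans deconjugative alkylation.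

Key step: step 8

Remark: the lactone ring is numbered O1, C2 (carbonyl), C3, C4, C5 (OCH2); the target is the trans (3R,4R) isomer.

Step 1
Reactants: 1 3-hydroxy-4,5-dimethoxybenzaldehyde
Product: 2 3-(benzyloxy)-4,5-dimethoxybenzaldehyde
Conditions: BnBr, K2CO3, DMF, rt
Reagents that add atoms: benzyl bromide, BrCc1ccccc1
Why: Williamson ether synthesis, in which the phenoxide formed with K2CO3 is O-benzylated by SN2 displacement, masking the only acidic OH so that it survives the enolate, chloromethylation and nickel steps.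

Step 2
Reactants: 2 3-(benzyloxy)-4,5-dimethoxybenzaldehyde
Product: 3 [3-(benzyloxy)-4,5-dimethoxyphenyl]methanol
Conditions: NaBH4, MeOH, 0 °C
Reagents that add atoms: none
Why: Chemoselective hydride reduction of the aryl aldehyde to the benzylic alcohol, with the benzyl and methyl ethers inert to NaBH4.

Step 3
Reactants: 3 [3-(benzyloxy)-4,5-dimethoxyphenyl]methanol
Product: 4 1-(benzyloxy)-5-(bromomethyl)-2,3-dimethoxybenzene
Conditions: PBr3, CH2Cl2, 0 °C
Reagents that add atoms: phosphorus tribromide, BrP(Br)Br
Why: Bromination of the primary benzylic alcohol through its phosphite ester (SN2 by bromide), which should be fast at 0 °C for an electron-rich benzylic alcohol; the bromide is used directly.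

Step 4
Reactants: 5 (4R)-4-benzyl-1,3-oxazolidin-2-one; 6 (2E)-but-2-enoyl chloride
Product: 8 (4R)-4-benzyl-3-[(2E)-but-2-enoyl]-1,3-oxazolidin-2-one, via lithium oxazolidinide 7 (not isolated)
Conditions: n-BuLi, THF, −78 °C; then 6, −78 → 0 °C
Reagents that add atoms: none
Why: N-Acylation of the lithiated oxazolidinone by the acid chloride installs the Evans auxiliary under kinetic conditions that leave the (E)-enoyl unit untouched.

Step 5
Reactants: 8 (4R)-4-benzyl-3-[(2E)-but-2-enoyl]-1,3-oxazolidin-2-one; 4 1-(benzyloxy)-5-(bromomethyl)-2,3-dimethoxybenzene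
Product: 10 (4R)-4-benzyl-3-[(2R)-2-{[3-(benzyloxy)-4,5-dimethoxyphenyl]methyl}but-3-enoyl]-1,3-oxazolidin-2-one, via sodium dienolate 9 (not isolated)
Conditions: NaN(SiMe3)2, THF, −78 °C; then 4, −78 → −40 °C
Reagents that add atoms: none
Why: Evans deconjugative alkylation, in which NaN(SiMe3)2 removes a γ-hydrogen of the s-cis enoyl imide to give the chelated (Z)-dienolate 9, which is alkylated at its α-carbon on the face opposite the auxiliary benzyl group, setting the (2R) centre (the later C3) and moving the double bond to the β,γ-position.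

Step 6
Reactants: 10 (4R)-4-benzyl-3-[(2R)-2-{[3-(benzyloxy)-4,5-dimethoxyphenyl]methyl}but-3-enoyl]-1,3-oxazolidin-2-one
Product: 12 (2R)-2-{[3-(benzyloxy)-4,5-dimethoxyphenyl]methyl}but-3-enoic acid, via peroxy acid 11 (not isolated)
Conditions: LiOH, H2O2 (30% aq.), THF/H2O, 0 °C; then aq. Na2SO3; then HCl to pH 2
Reagents that add atoms: hydrogen peroxide, OO (one oxygen becomes the carboxyl OH)
Why: Hydroperoxide anion, a weakly basic α-effect nucleophile, attacks the exocyclic imide carbonyl selectively, so the auxiliary is released without removal of the acidic α-hydrogen (no epimerization, no conjugation), and sulfite reduces the percarboxylate 11 to the acid.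

Step 7
Reactants: 12 (2R)-2-{[3-(benzyloxy)-4,5-dimethoxyphenyl]methyl}but-3-enoic acid; 13 chloromethyl chlorosulfate
Product: 14 chloromethyl (2R)-2-{[3-(benzyloxy)-4,5-dimethoxyphenyl]methyl}but-3-enoate
Conditions: NaHCO3, Bu4NHSO4 (cat.), CH2Cl2/H2O, rt
Reagents that add atoms: none
Why: Phase-transfer O-alkylation of the carboxylate, in which the chlorosulfate of 13 is displaced far faster than its chloride, under conditions (aqueous NaHCO3) too weakly basic to touch the α-stereocentre.

Step 8
Reactants: 14 chloromethyl (2R)-2-{[3-(benzyloxy)-4,5-dimethoxyphenyl]methyl}but-3-enoate; 15 4-iodo-1,2-dimethoxybenzene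
Product: 17 (3R,4R)-3-{[3-(benzyloxy)-4,5-dimethoxyphenyl]methyl}-4-[(3,4-dimethoxyphenyl)methyl]oxolan-2-one, via iodomethyl ester 16 (not isolated)
Conditions: NiBr2·DME (5 mol%, DME = 1,2-dimethoxyethane), 4,4'-di-tert-butyl-2,2'-bipyridine (5 mol%), Mn powder (3 equiv), NaI (1.2 equiv), 15 (2 equiv), DMA, 60 °C, 14 added by syringe pump over 6 h
Reagents that add atoms: none
Why: Proposed new method: iodide exchange gives iodomethyl ester 16, from which monovalent nickel (formed by Mn reduction) abstracts iodine to give the acyloxymethyl radical at the O–CH2 carbon; this radical adds to the internal carbon of the vinyl group, closing the lactone ring through the C4–C5 bond, and the exocyclic primary radical is captured by the aryl nickel species (divalent nickel, from oxidative addition of 15 to zerovalent nickel) and released by reductive elimination as the CH2–aryl bond, Mn turning the catalyst over. The closest known reaction types are the nickel-catalysed reductive cyclization/arylation of haloacetal- and haloalkyl-tethered alkenes with aryl iodides and the tin hydride cyclization of unsaturated acyloxymethyl radicals; new is their combination through an ester tether. The one ring closed is the five-membered lactone, by 5-exo-trig radical closure (6-endo is stereoelectronically disfavoured). The new stereocentre C4 is controlled by the existing C3 centre: in the chair-like Beckwith–Houk transition state the C3 arylmethyl group sits pseudo-equatorial, which should place the two arms trans (3R,4R); any cis isomer is removed by chromatography and not epimerized, since epimerization at C3 would lead into the enantiomeric trans series. The step needs cyclization to outrun direct aryl coupling of the uncyclized radical despite the unreactive s-trans ester rotamer, which low catalyst loading, dilution, slow addition of 14, 60 °C and the Thorpe–Ingold effect of the C3 substituent should secure, while the aryl iodide reacts by two-electron oxidative addition and the alkyl iodide by halogen-atom abstraction. The medium is neutral, so the C3 hydrogen, the benzyl ether and the methyl ethers should be untouched.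

Step 9
Reactants: 17 (3R,4R)-3-{[3-(benzyloxy)-4,5-dimethoxyphenyl]methyl}-4-[(3,4-dimethoxyphenyl)methyl]oxolan-2-one
Product: 18 (3R,4R)-4-[(3,4-dimethoxyphenyl)methyl]-3-[(3-hydroxy-4,5-dimethoxyphenyl)methyl]oxolan-2-one
Conditions: H2 (1 atm), 10% Pd/C, EtOAc/EtOH, rt
Reagents that add atoms: none
Why: Hydrogenolysis of the aryl benzyl ether over palladium on carbon frees the phenol, while the lactone, the methyl ethers and both stereocentres, which carry no reducible group, are untouched.

Compound list
1 | 3-hydroxy-4,5-dimethoxybenzaldehyde | O=Cc1cc(O)c(OC)c(OC)c1 | starting material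
2 | 3-(benzyloxy)-4,5-dimethoxybenzaldehyde | O=Cc1cc(OCc2ccccc2)c(OC)c(OC)c1 | intermediate
3 | [3-(benzyloxy)-4,5-dimethoxyphenyl]methanol | OCc1cc(OCc2ccccc2)c(OC)c(OC)c1 | intermediate
4 | 1-(benzyloxy)-5-(bromomethyl)-2,3-dimethoxybenzene | BrCc1cc(OCc2ccccc2)c(OC)c(OC)c1 | intermediate
5 | (4R)-4-benzyl-1,3-oxazolidin-2-one | O=C1N[C@H](Cc2ccccc2)CO1 | starting material
6 | (2E)-but-2-enoyl chloride | C/C=C/C(Cl)=O | starting material
7 | lithium (4R)-4-benzyl-2-oxo-1,3-oxazolidin-3-ide | [Li+].O=C1OC[C@@H](Cc2ccccc2)[N-]1 | intermediate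
8 | (4R)-4-benzyl-3-[(2E)-but-2-enoyl]-1,3-oxazolidin-2-one | C/C=C/C(=O)N1[C@H](Cc2ccccc2)COC1=O | intermediate
9 | sodium (1Z)-1-[(4R)-4-benzyl-2-oxo-1,3-oxazolidin-3-yl]buta-1,3-dien-1-olate | [Na+].[O-]/C(=C\C=C)N1[C@H](Cc2ccccc2)COC1=O | intermediate
10 | (4R)-4-benzyl-3-[(2R)-2-{[3-(benzyloxy)-4,5-dimethoxyphenyl]methyl}but-3-enoyl]-1,3-oxazolidin-2-one | C=C[C@@H](Cc1cc(OCc2ccccc2)c(OC)c(OC)c1)C(=O)N1[C@H](Cc2ccccc2)COC1=O | intermediate
11 | (2R)-2-{[3-(benzyloxy)-4,5-dimethoxyphenyl]methyl}but-3-eneperoxoic acid (formed as its lithium salt) | C=C[C@@H](Cc1cc(OCc2ccccc2)c(OC)c(OC)c1)C(=O)OO | intermediate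
12 | (2R)-2-{[3-(benzyloxy)-4,5-dimethoxyphenyl]methyl}but-3-enoic acid | C=C[C@@H](Cc1cc(OCc2ccccc2)c(OC)c(OC)c1)C(=O)O | intermediate
13 | chloromethyl chlorosulfate | ClCOS(Cl)(=O)=O | starting material
14 | chloromethyl (2R)-2-{[3-(benzyloxy)-4,5-dimethoxyphenyl]methyl}but-3-enoate | C=C[C@@H](Cc1cc(OCc2ccccc2)c(OC)c(OC)c1)C(=O)OCCl | intermediate
15 | 4-iodo-1,2-dimethoxybenzene | COc1ccc(I)cc1OC | starting material
16 | iodomethyl (2R)-2-{[3-(benzyloxy)-4,5-dimethoxyphenyl]methyl}but-3-enoate | C=C[C@@H](Cc1cc(OCc2ccccc2)c(OC)c(OC)c1)C(=O)OCI | intermediate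
17 | (3R,4R)-3-{[3-(benzyloxy)-4,5-dimethoxyphenyl]methyl}-4-[(3,4-dimethoxyphenyl)methyl]oxolan-2-one | COc1ccc(C[C@H]2COC(=O)[C@@H]2Cc2cc(OCc3ccccc3)c(OC)c(OC)c2)cc1OC | intermediate
18 | (3R,4R)-4-[(3,4-dimethoxyphenyl)methyl]-3-[(3-hydroxy-4,5-dimethoxyphenyl)methyl]oxolan-2-one | COc1ccc(C[C@H]2COC(=O)[C@@H]2Cc2cc(O)c(OC)c(OC)c2)cc1OC | target

Total step count: 9. Longest linear sequence: 8 steps (steps 1, 2, 3, 5, 6, 7, 8, 9); step 4 is a one-step side branch.

Steps most likely to fail

1. Step 8. The acyloxymethyl radical may be captured by aryl nickel, or reduced, before it cyclizes, because rotation of the ester into the reactive s-cis rotamer is slow. Translocation of the radical to the benzylic CH2 by 1,5-hydrogen transfer and poor facial selectivity at C4 are further risks. The fallback sets out from 14 and comes back at 17, using known chemistry only. Cross-metathesis of 14 with commercial 3,4-dimethoxystyrene (second-generation Grubbs catalyst, CH2Cl2, 40 °C) should give chloromethyl (2R,3E)-2-{[3-(benzyloxy)-4,5-dimethoxyphenyl]methyl}-4-(3,4-dimethoxyphenyl)but-3-enoate F1, so that the aryl group is in place before the ring closure. Halide exchange (NaI, acetone, rt) should give the iodomethyl ester F2. Slow addition of Bu3SnH with AIBN in benzene at 80 °C should then close the same ring bond by the known 5-exo cyclization of an acyloxymethyl radical, here onto a styrene, which is faster because a benzylic radical results. Hydrogen transfer from tin gives 17, with the same trans preference.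

2. Step 5. The extended dienolate may be alkylated at the γ-carbon, the double bond of the product may migrate back into conjugation by proton exchange with unreacted dienolate, or facial selectivity may be eroded. The fallback sets out from 5 and 4 and comes back at 10. γ-Butyrolactone is opened with PhSeNa ((PhSe)2, NaBH4, DMF, 120 °C) to 4-(phenylselanyl)butanoic acid F3. Coupling with 5 (DCC, DMAP cat., CH2Cl2) gives (4R)-4-benzyl-3-[4-(phenylselanyl)butanoyl]-1,3-oxazolidin-2-one F4. An ordinary Evans alkylation of its simple (Z)-enolate (NaN(SiMe3)2, THF, −78 °C, then 4) should give (4R)-4-benzyl-3-[(2R)-2-{[3-(benzyloxy)-4,5-dimethoxyphenyl]methyl}-4-(phenylselanyl)butanoyl]-1,3-oxazolidin-2-one F5. Oxidation (H2O2, pyridine, CH2Cl2, 0 °C → rt) gives the selenoxide F6, whose syn-elimination unveils the vinyl group of 10.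

3. Step 6. Under the basic cleavage the β,γ-double bond may migrate into conjugation, with loss of the C3 stereocentre through enolization, or the hindered imide may be opened at the ring carbonyl. The fallback sets out from 10 and comes back at 12. Reductive cleavage (LiBH4, MeOH 1 equiv, Et2O, 0 °C) should give (2R)-2-{[3-(benzyloxy)-4,5-dimethoxyphenyl]methyl}but-3-en-1-ol F7 and recovered 5. Buffered Dess–Martin oxidation (NaHCO3, CH2Cl2, 0 °C) gives (2R)-2-{[3-(benzyloxy)-4,5-dimethoxyphenyl]methyl}but-3-enal F8, which is used at once. Pinnick oxidation (NaClO2, NaH2PO4, 2-methyl-2-butene, t-BuOH/H2O) then gives 12 without a basic step.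

Further compounds
F1 | step 8 | chloromethyl (2R,3E)-2-{[3-(benzyloxy)-4,5-dimethoxyphenyl]methyl}-4-(3,4-dimethoxyphenyl)but-3-enoate | COc1ccc(/C=C/[C@@H](Cc2cc(OCc3ccccc3)c(OC)c(OC)c2)C(=O)OCCl)cc1OC
F2 | step 8 | iodomethyl (2R,3E)-2-{[3-(benzyloxy)-4,5-dimethoxyphenyl]methyl}-4-(3,4-dimethoxyphenyl)but-3-enoate | COc1ccc(/C=C/[C@@H](Cc2cc(OCc3ccccc3)c(OC)c(OC)c2)C(=O)OCI)cc1OC
F3 | step 5 | 4-(phenylselanyl)butanoic acid | OC(=O)CCC[Se]c1ccccc1
F4 | step 5 | (4R)-4-benzyl-3-[4-(phenylselanyl)butanoyl]-1,3-oxazolidin-2-one | O=C(CCC[Se]c1ccccc1)N1[C@H](Cc2ccccc2)COC1=O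
F5 | step 5 | (4R)-4-benzyl-3-[(2R)-2-{[3-(benzyloxy)-4,5-dimethoxyphenyl]methyl}-4-(phenylselanyl)butanoyl]-1,3-oxazolidin-2-one | c1ccccc1[Se]CC[C@@H](Cc1cc(OCc2ccccc2)c(OC)c(OC)c1)C(=O)N1[C@H](Cc2ccccc2)COC1=O
F6 | step 5 | selenoxide of F5 (mixture at selenium) | O=[Se](c1ccccc1)CC[C@@H](Cc1cc(OCc2ccccc2)c(OC)c(OC)c1)C(=O)N1[C@H](Cc2ccccc2)COC1=O
F7 | step 6 | (2R)-2-{[3-(benzyloxy)-4,5-dimethoxyphenyl]methyl}but-3-en-1-ol | C=C[C@@H](Cc1cc(OCc2ccccc2)c(OC)c(OC)c1)CO
F8 | step 6 | (2R)-2-{[3-(benzyloxy)-4,5-dimethoxyphenyl]methyl}but-3-enal | C=C[C@@H](Cc1cc(OCc2ccccc2)c(OC)c(OC)c1)C=O
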